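The cyclohexene core (C1 acyl, C2 guaiacyl, C3H2, C4=C5, C6 veratryl) is dissected into three two-carbon π-units: C6–C1 from a veratrylidene acetone, C4=C5 from a silylacetylene and C2–C3 from O-silylated 4-vinylguaiacol. One chiral nickel(0) catalyst should join them in a single operation, making C5–C6, C3–C4 and C1–C2, closing the six-membered ring and setting C1, C2 and C6 in the all-equatorial array, in which C1 (α to the ketone) is also the thermodynamic epimer. The precursors are thus two purchased compounds and one silyl ether; the enolised diketone arm is then grown from the methyl ketone by Claisen acetylation and a boron-templated aldol condensation with vanillin.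

Key step: step 2

Remark on numbering: in all names C1 carries the acyl group, C2 the guaiacyl ring, C3 is CH2, C4=C5 is the alkene (next to the veratryl-bearing C6), so the ring is named as a cyclohex-4-en-1-yl unit and the silicon of the key-step product sits on C4.
Remark on descriptors: the target is (1R,2S,6R) in this numbering (acyl trans to both aryl groups, aryl groups cis); compound 5 is (1R,2S,6S) with the same spatial arrangement, because the silylated C4 raises the CIP rank of the C5 branch at C6.
Assumption on the catalyst: the sense of induction of the chiral ligand cannot be predicted, so the ligand antipode that gives the drawn enantiomer is taken to be found by screening; nickel-bound species of the catalytic cycle are described in the Why line of step 2 and are not numbered.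

Step 1
Reactants: 1 2-methoxy-4-vinylphenol (4-vinylguaiacol)
Product: 2 tert-butyl(2-methoxy-4-vinylphenoxy)dimethylsilane
Conditions: TBSCl, imidazole, DMF, 0 °C → rt
Reagents that add atoms: tert-butyldimethylsilyl chloride, CC(C)(C)[Si](C)(C)Cl
Why: Standard silylation of a phenol (TBSCl/imidazole) that leaves the vinyl group untouched and removes the acidic O–H, which would otherwise protonate nickel enolates in step 2.

Step 2
Reactants: 2 tert-butyl(2-methoxy-4-vinylphenoxy)dimethylsilane; 3 (E)-4-(3,4-dimethoxyphenyl)but-3-en-2-one; 4 ethynyltrimethylsilane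
Product: 5 1-[(1R,2S,6S)-2-(4-{[tert-butyl(dimethyl)silyl]oxy}-3-methoxyphenyl)-6-(3,4-dimethoxyphenyl)-4-(trimethylsilyl)cyclohex-4-en-1-yl]ethan-1-one
Conditions: Ni(cod)2 (10 mol%), ANIPE-type C2-symmetric chiral NHC (free carbene, 12 mol%), 2 (3 equiv), toluene, 30 °C, 3 and 4 (1.5 equiv) added slowly by syringe pump
Reagents that add atoms: none
Why: Proposed new method: Ni(0) carrying one bulky chiral carbene should undergo oxidative cyclisation with enone 3 and alkyne 4, bonding the alkyne CH terminus to the enone β-carbon (C5–C6) and leaving an alkenyl–Ni bond at the silylated C4 and a nickel enolate at C1; 2,1-insertion of styrene 2 into the alkenyl–Ni bond (C3–C4) then gives an η3-benzylnickel at C2, and C(sp3)–C(sp3) reductive elimination joins C1 to C2 and returns Ni(0). The closest known reaction types are the Ni(0)-catalysed [2+2+2] cycloaddition of two enones with one alkyne and the Ni-catalysed enone–alkyne reductive coupling, which share the first nickelacycle; here a styrene takes the place of the second enone. The cyclohexene ring is closed by reductive elimination from a seven-membered nickelacycle (a formal [2+2+2], with C1–C2 as the last bond). C6 is set by the ligand through enone-face selection in the oxidative cyclisation, C1 follows from the E geometry of 3 (suprafacial addition, retention on elimination) and is in any case the base-equilibratable all-equatorial position, and C2 should follow from π–σ–π equilibration of the benzylnickel and ring closure through the less crowded diastereomer, which places the guaiacyl ring cis to the veratryl ring. The step needs cross-selectivity among three π-partners: only the enone/alkyne pair is electronically matched for oxidative cyclisation, the electron-rich styrene (used in excess) is reluctant to cyclise but inserts readily, the silyl group fixes the alkyne orientation and retards alkyne oligomerisation, and slow addition of 3 and 4 keeps enone–alkyne–enone adducts down.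

Step 3
Reactants: 5 the vinylsilane ketone from step 2
Product: 6 1-[(1R,2S,6R)-2-(4-{[tert-butyl(dimethyl)silyl]oxy}-3-methoxyphenyl)-6-(3,4-dimethoxyphenyl)cyclohex-4-en-1-yl]ethan-1-one
Conditions: CF3CO2H, CH2Cl2, 0 °C → rt; aq. NaHCO3
Reagents that add atoms: none
Why: Electrophilic ipso-protodesilylation of a vinylsilane, in which protonation at the silicon-bearing C4 gives a β-silyl-stabilised cation at C5 that loses silicon, so the C4=C5 bond stays in place while the far less acid-labile aryl silyl ether, the ketone and the three stereocentres should be untouched.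

Step 4
Reactants: 6 the methyl ketone from step 3
Product: 7 1-[(1R,2S,6R)-2-(4-{[tert-butyl(dimethyl)silyl]oxy}-3-methoxyphenyl)-6-(3,4-dimethoxyphenyl)cyclohex-4-en-1-yl]butane-1,3-dione (largely enolised)
Conditions: 1-acetylbenzotriazole, MgBr2·OEt2, i-Pr2NEt, CH2Cl2, rt; 1 M HCl work-up
Reagents that add atoms: 1-acetyl-1H-benzotriazole, CC(=O)n1nnc2ccccc21
Why: Crossed Claisen condensation under soft enolisation, where the magnesium enolate of the unhindered methyl side is C-acylated by the N-acylbenzotriazole and the reaction is driven by formation of the magnesium diketonate, which only acylation at CH3 allows; C1 is hindered and already in its thermodynamic configuration.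

Step 5
Reactants: 7 the silyl-protected diketone from step 4
Product: 8 1-[(1R,2S,6R)-6-(3,4-dimethoxyphenyl)-2-(4-hydroxy-3-methoxyphenyl)cyclohex-4-en-1-yl]butane-1,3-dione
Conditions: TBAF, AcOH, THF, 0 °C
Reagents that add atoms: none
Why: Fluoride-mediated cleavage of the aryl silyl ether, buffered with acetic acid so that the enolisable diketone is not exposed to basic fluoride.

Step 6
Reactants: 8 the phenolic diketone from step 5; 9 vanillin
Product: 12 (2Z,4E)-1-[(1R,2S,6R)-6-(3,4-dimethoxyphenyl)-2-(4-hydroxy-3-methoxyphenyl)cyclohex-4-en-1-yl]-3-hydroxy-5-(4-hydroxy-3-methoxyphenyl)penta-2,4-dien-1-one (target CNP0290899.1), via dibutoxyboron diketonate 10 (not isolated), via boron-chelated curcuminoid 11 (not isolated)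
Conditions: B2O3, B(On-Bu)3, EtOAc, 70 °C; 9; n-BuNH2 (cat., slow addition), 70 °C; then 0.4 M aq. HCl, 60 °C
Reagents that add atoms: none
Why: Pabon-type boron-templated aldol condensation, in which chelation of the 1,3-diketone to boron blocks the central carbon and makes the terminal CH3 the nucleophile, amine-mediated addition to vanillin and E1cB dehydration give the E-styryl unit, and dilute acid releases the enolised diketone; free phenols are tolerated, condensation at the hindered methine C1 cannot lead to an alkene, and any equilibration at C1 returns the all-equatorial isomer.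

Compound list
1 | 2-methoxy-4-vinylphenol | C=Cc1ccc(O)c(OC)c1 | starting material
2 | tert-butyl(2-methoxy-4-vinylphenoxy)dimethylsilane | C=Cc1ccc(O[Si](C)(C)C(C)(C)C)c(OC)c1 | intermediate
3 | (E)-4-(3,4-dimethoxyphenyl)but-3-en-2-one | CC(=O)/C=C/c1ccc(OC)c(OC)c1 | starting material
4 | ethynyltrimethylsilane | C#C[Si](C)(C)C | starting material
5 | 1-[(1R,2S,6S)-2-(4-{[tert-butyl(dimethyl)silyl]oxy}-3-methoxyphenyl)-6-(3,4-dimethoxyphenyl)-4-(trimethylsilyl)cyclohex-4-en-1-yl]ethan-1-one | CC(=O)[C@@H]1[C@@H](c2ccc(O[Si](C)(C)C(C)(C)C)c(OC)c2)CC([Si](C)(C)C)=C[C@H]1c1ccc(OC)c(OC)c1 | intermediate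
6 | 1-[(1R,2S,6R)-2-(4-{[tert-butyl(dimethyl)silyl]oxy}-3-methoxyphenyl)-6-(3,4-dimethoxyphenyl)cyclohex-4-en-1-yl]ethan-1-one | CC(=O)[C@@H]1[C@@H](c2ccc(O[Si](C)(C)C(C)(C)C)c(OC)c2)CC=C[C@H]1c1ccc(OC)c(OC)c1 | intermediate
7 | 1-[(1R,2S,6R)-2-(4-{[tert-butyl(dimethyl)silyl]oxy}-3-methoxyphenyl)-6-(3,4-dimethoxyphenyl)cyclohex-4-en-1-yl]butane-1,3-dione | CC(=O)CC(=O)[C@@H]1[C@@H](c2ccc(O[Si](C)(C)C(C)(C)C)c(OC)c2)CC=C[C@H]1c1ccc(OC)c(OC)c1 | intermediate
8 | 1-[(1R,2S,6R)-6-(3,4-dimethoxyphenyl)-2-(4-hydroxy-3-methoxyphenyl)cyclohex-4-en-1-yl]butane-1,3-dione | CC(=O)CC(=O)[C@@H]1[C@@H](c2ccc(O)c(OC)c2)CC=C[C@H]1c1ccc(OC)c(OC)c1 | intermediate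
9 | vanillin | COc1cc(C=O)ccc1O | starting material
10 | dibutoxyboron chelate of diketone 8 (2,2-dibutoxy-1,3,2-dioxaborinine form) | CC1=CC([C@@H]2[C@@H](c3ccc(O)c(OC)c3)CC=C[C@H]2c2ccc(OC)c(OC)c2)=[O+][B-](OCCCC)(OCCCC)O1 | intermediate (not isolated)
11 | dibutoxyboron chelate of the target | COc1cc(/C=C/C2=CC([C@@H]3[C@@H](c4ccc(O)c(OC)c4)CC=C[C@H]3c3ccc(OC)c(OC)c3)=[O+][B-](OCCCC)(OCCCC)O2)ccc1O | intermediate (not isolated)
12 | (2Z,4E)-1-[(1R,2S,6R)-6-(3,4-dimethoxyphenyl)-2-(4-hydroxy-3-methoxyphenyl)cyclohex-4-en-1-yl]-3-hydroxy-5-(4-hydroxy-3-methoxyphenyl)penta-2,4-dien-1-one | COc1cc(/C=C/C(O)=C/C(=O)[C@@H]2[C@@H](c3ccc(O)c(OC)c3)CC=C[C@H]2c2ccc(OC)c(OC)c2)ccc1O | target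

Total step count: 6
Longest linear sequence: 6 steps (1 → 2 → 5 → 6 → 7 → 8 → 12)

Steps most likely to fail

Step 2 (three-component nickel cycloaddition). The catalytic cycle may leave the intended path at several points:
- β-hydride elimination from the benzylnickel may outrun ring-closing reductive elimination and give open-chain dienyl ketones;
- enone–alkyne–enone coupling or alkyne oligomerisation may outcompete styrene insertion;
- facial discrimination by the ligand may be weak, lowering the enantiomeric purity or giving the C2 epimer.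

Fallback with known chemistry, setting out from vanillin 9 and returning at 6, so that steps 2 and 3 are bypassed: vanillin 9 would be condensed with acetone (aq. NaOH, Claisen–Schmidt) to (E)-4-(4-hydroxy-3-methoxyphenyl)but-3-en-2-one F1, which would be silylated (TBSCl, imidazole) to (E)-4-(4-{[tert-butyl(dimethyl)silyl]oxy}-3-methoxyphenyl)but-3-en-2-one F2. Purchased (E)-3,4-dimethoxycinnamaldehyde (COc1ccc(/C=C/C=O)cc1OC) would be methylenated with Ph3P=CH2 in THF to (E)-1-(3,4-dimethoxyphenyl)buta-1,3-diene F3. Heating F2 with F3 (toluene, 150–170 °C, sealed tube, BHT) should give a thermal Diels–Alder adduct with "ortho" orientation: the diene CH2 terminus bonds to the aryl-bearing β-carbon of the enone and the aryl-bearing diene terminus to the α-carbon. The E dienophile fixes C1/C2 trans, and the transition state with the acetyl group exo leads to the racemic all-trans adduct F4. This would be separated from its acetyl-endo diastereomer by chromatography and resolved by preparative HPLC on a chiral phase to give 6.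

Step 4 (Claisen acetylation). Enolisation of the hindered ketone by the mild Mg(II)/amine system may be slow, or the enolate may be acylated on oxygen or twice. Fallback setting out from 6 and returning at 7: the kinetic lithium enolate of 6 (LDA, THF, −78 °C, deprotonation at CH3) would be added to acetaldehyde to give the β-hydroxy ketone F5 (carbinol epimers, of no consequence), and oxidation with Dess–Martin periodinane (NaHCO3, CH2Cl2) would give diketone 7.

Step 6 (boron-templated condensation). Condensation of the bulky boron chelate may stall, the aldehyde may attack the central carbon if chelation is incomplete, or the product may degrade during acidic release from boron. Fallback setting out from 7 and 9 and returning at 12, so that step 5 is bypassed as well: vanillin 9 would be silylated (TBSCl, imidazole) to 4-{[tert-butyl(dimethyl)silyl]oxy}-3-methoxybenzaldehyde F6. Diketone 7 would be converted with LDA (2.2 equiv, THF, −78 → 0 °C) into its 1,3-dianion, which should react at the terminal methyl carbon with F6 (Hauser-type dianion aldol) to give the δ-hydroxy-β-diketone F7. Dehydration (cat. TsOH, toluene, or MsCl/Et3N) would give the bis-silyl ether of the target F8, and TBAF/AcOH in THF at 0 °C would remove both silyl groups to give 12.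

Further compounds
F1 | step 2 | (E)-4-(4-hydroxy-3-methoxyphenyl)but-3-en-2-one | CC(=O)/C=C/c1ccc(O)c(OC)c1
F2 | step 2 | (E)-4-(4-{[tert-butyl(dimethyl)silyl]oxy}-3-methoxyphenyl)but-3-en-2-one | CC(=O)/C=C/c1ccc(O[Si](C)(C)C(C)(C)C)c(OC)c1
F3 | step 2 | (E)-1-(3,4-dimethoxyphenyl)buta-1,3-diene | C=C/C=C/c1ccc(OC)c(OC)c1
F4 | step 2 | racemic all-trans 1-[2-(4-{[tert-butyl(dimethyl)silyl]oxy}-3-methoxyphenyl)-6-(3,4-dimethoxyphenyl)cyclohex-4-en-1-yl]ethan-1-one (racemate of 6; one enantiomer drawn) | CC(=O)[C@@H]1[C@@H](c2ccc(O[Si](C)(C)C(C)(C)C)c(OC)c2)CC=C[C@H]1c1ccc(OC)c(OC)c1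
F5 | step 4 | 1-[(1R,2S,6R)-2-(4-{[tert-butyl(dimethyl)silyl]oxy}-3-methoxyphenyl)-6-(3,4-dimethoxyphenyl)cyclohex-4-en-1-yl]-3-hydroxybutan-1-one (carbinol epimers) | CC(O)CC(=O)[C@@H]1[C@@H](c2ccc(O[Si](C)(C)C(C)(C)C)c(OC)c2)CC=C[C@H]1c1ccc(OC)c(OC)c1
F6 | step 6 | 4-{[tert-butyl(dimethyl)silyl]oxy}-3-methoxybenzaldehyde | COc1cc(C=O)ccc1O[Si](C)(C)C(C)(C)C
F7 | step 6 | 5-(4-{[tert-butyl(dimethyl)silyl]oxy}-3-methoxyphenyl)-1-[(1R,2S,6R)-2-(4-{[tert-butyl(dimethyl)silyl]oxy}-3-methoxyphenyl)-6-(3,4-dimethoxyphenyl)cyclohex-4-en-1-yl]-5-hydroxypentane-1,3-dione (carbinol epimers) | COc1cc(C(O)CC(=O)CC(=O)[C@@H]2[C@@H](c3ccc(O[Si](C)(C)C(C)(C)C)c(OC)c3)CC=C[C@H]2c2ccc(OC)c(OC)c2)ccc1O[Si](C)(C)C(C)(C)C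
F8 | step 6 | bis(tert-butyldimethylsilyl) ether of target 12 | COc1cc(/C=C/C(O)=C/C(=O)[C@@H]2[C@@H](c3ccc(O[Si](C)(C)C(C)(C)C)c(OC)c3)CC=C[C@H]2c2ccc(OC)c(OC)c2)ccc1O[Si](C)(C)C(C)(C)C
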